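Electrophile charged is either still present or has reacted, whatever it has become, so the part reacted is read straight from the electrophile column, and the shortfall of electrophile plus target needs no explanation for this purpose.

common to all: electrophile 0.30 M

| flask | nucleophile | protic impurity | remark | time |
|---|---|---|---|---|
| ash | 0.48 M | 0.30 M | run made earlier |  |
| alder | 0.49 M | 0.30 M | run made earlier |  |
| birch | 0.55 M | 0.30 M | run made earlier |  |
| red | 0.390 M | 0.300 M |  | 20 h |
| violet | 0.580 M | 0.300 M |  | 20 h |

| run | time / h | electrophile / % | target / % |
|---|---|---|---|
| ash | 2.00 | 61.3 | 33.6 |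
| ash | 5.00 | 43.7 | 50.0 |
| ash | 10.0 | 33.5 | 56.1 |
| ash | 15.0 | 28.1 | 58.8 |
| ash | 20.0 | 26.5 | 60.4 |
| alder | 4.00 | 46.9 | 47.0 |
| alder | 8.00 | 34.7 | 56.0 |
| alder | 12.0 | 30.9 | 59.7 |
| alder | 15.0 | 28.1 | 60.3 |
| alder | 20.0 | 25.5 | 62.0 |
| birch | 2.00 | 58.3 | 38.3 |
| birch | 5.00 | 38.5 | 54.7 |
| birch | 10.0 | 27.7 | 64.1 |
| birch | 15.0 | 23.6 | 66.8 |
| birch | 20.0 | 21.6 | 67.9 |

(standard deviation of a reading: 0.5 percentage points)



* part of the electrophile that has reacted at the end, red
* part of the electrophile that has reacted at the end, violet
* what raising the concentration of nucleophile from its lowest to its highest value here does to the part of the electrophile that has reacted (changes below 5 percentage points count as none) (it rises / it falls / no change)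

At 20 h the part reacted is 73.5 % in ash and 78.4 % in birch. Going from ash to birch adds 0.0700 M of nucleophile and gives a nucleophile return of 0.210, the moles of electrophile additionally reacted by a fixed time per additional mole of nucleophile charged, other charges held. As a reading from two scattered values, it carries a scatter of 0.0303.

Now the question turned round: for "no change", the span from red to violet, 0.190 M, has to move the part reacted by less than 5 percentage points, which requires a return below 0.0789. The reading stands higher than that, by 4.33 times its scatter, so the part reacted should rise. This reckoning, which assumes the return holds beyond the runs, puts red at 67.2 % from ash and violet at 80.5 % from birch.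

The forecast gives 59 % for red and 81 % for violet, with the verdict it rises, on the ground that “the nucleophile is exhausted at about 60% conversion” in red. For violet it lies close to this reckoning, but for red it lies lower by 8.2 points.

The flask gives 67.6 % for red and 80.8 % for violet; the verdict is it rises, by 13 points.

    electrophile + nucleophile → acid set free + target (k = 0.0110 L mol⁻¹ min⁻¹)
    nucleophile + acid set free ⇌ protonated nucleophile, settled at all times (K = 1300 L mol⁻¹)
    nucleophile + protic impurity → quenched reagent (k = 0.00515 L mol⁻¹ min⁻¹)
    2 electrophile → self-condensation product (k = 0.00103 L mol⁻¹ min⁻¹)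

At 20.0 h red holds 1.9 % of its nucleophile free, less than the 32 % of its electrophile, with nucleophile the limiting reagent. Carried from violet to the neighbour of red charged with 0.66 M of nucleophile, the return of 0.210 gives 86.4 %, and that flask stands at 85.9 %.

(The numbers in the tables stem from a simulated flask on assumed constants; scatter was added.)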